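If I follow each mole of substrate to where it ends, the books for autumn and noon need one quantity, and I read it from the runs so far.

the same everywhere: catalyst 0.50 mM
- beta: substrate 0.31 M; other conformer 0.50 M; temperature 10 °C; run made earlier
- alpha: substrate 0.48 M; other conformer 0.50 M; temperature 25 °C; run made earlier
- theta: substrate 1.1 M; other conformer 0.50 M; temperature 10 °C; run made earlier
- autumn: substrate 1.0 M; other conformer 0.500 M; temperature 25 °C; time 12 h
- noon: substrate 0.25 M; other conformer 0.500 M; temperature 25 °C; time 12 h

- beta (time / h: target / %): 2.00: 17.3; 4.00: 25.9; 8.00: 32.4; 12.0: 32.7; 15.0: 32.1
- alpha (time / h: target / %): 0.667: 16.7; 1.33: 26.0; 2.50: 31.0; 4.00: 34.3; 8.00: 33.8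
- theta (time / h: target / %): 1.33: 23.1; 3.00: 41.0; 5.00: 50.4; 8.00: 56.9; 15.0: 59.3

(standard deviation of a reading: 0.5 percentage points)

- on the list of suspects stand: substrate + catalyst -> catalyst + target; substrate <-> other conformer; catalyst + other conformer -> catalyst + isomer of the product; substrate -> uncatalysed product
- in a conversion other conformer counts as not yet reacted

* which of the two ends with the higher amount of target, in percent of the substrate and other conformer together charged ("neither" if they lie within 2 percentage points) (autumn / noon / neither)
* target at the end, in percent of the substrate and other conformer together charged, autumn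
* target at the end, in percent of the substrate and other conformer together charged, noon

The alpha run stands at the temperature of both new flasks, with the same catalyst charge and the same other conformer charge, and its last two readings average 34.0%. Turned into moles, this gives 69.5% for the target share f, the moles of target at the plateau per mole of substrate charged, which is the selectivity for target. At 10 °C, beta gives 85.4% and theta 86.3%, though substrate goes from 0.31 M to 1.1 M at the same other conformer charge. I therefore assume that f holds at 25 °C for the substrate charges of autumn and noon, and that other conformer adds no target. Alpha stands at half its plateau at 0.667 h, and I take that half-life over to autumn and noon, which hold the same catalyst charge. My ledger then reads: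

Half-lives in 12 h: n = 18.0, leaving <0.001% of the substrate

Autumn: 1.0 M substrate, 0.695 M to target, 0.305 M elsewhere

Noon: 0.25 M substrate, 0.174 M to target, 0.0762 M elsewhere

Target over substrate and other conformer charged: autumn 46.3%, noon 23.2%

So I expect autumn to end higher by 23 percentage points, more than the margin of 2 points.

The forecast says autumn, with 46.3% for autumn and 23.1% for noon, holding that “The yield per substrate therefore doesn't depend on concentration”; its noon figure stands 0.100 points under mine.

The flasks give autumn as the higher, with 46.4% for autumn and 23.3% for noon.

    substrate + catalyst → catalyst + target (k = 0.410 M⁻¹ s⁻¹, Ea = 39.0 kJ mol⁻¹)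
    substrate ⇌ other conformer (K = 10.0, k = 3.20 × 10⁻⁵ s⁻¹, Ea = 102 kJ mol⁻¹, ΔH = −54.0 kJ mol⁻¹)
    catalyst + other conformer → catalyst + isomer of the product (k = 2.00 M⁻¹ s⁻¹, Ea = 42.0 kJ mol⁻¹)
    substrate → uncatalysed product (k = 5.80 × 10⁻⁵ s⁻¹, Ea = 88.0 kJ mol⁻¹)
    (constants at 25 °C)

Read back through the ledger, these results give a target share of 69.6% in autumn and 70.0% in noon. The neighbouring flask is noon with 0.62 M of substrate, and the same entry, f times its substrate over its substrate and other conformer together, gives 38.5%. At 12.0 h that flask holds 0% of its substrate and ends at 38.6% target, which is 7.8 points less than autumn.

(The readings are calculated with made-up constants; scatter was added.)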